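(The runs stem from a simulated flask for substances that don't exist; the scatter is artificial.)

Each flask stops at 2.0 min with a leftover of E, and we want the part of the charge that has become Q by then. The proposed steps are E to Q, a pair of E to L, and Q to D and back.

| setting | beta | eta | Monday's | Tuesday's | Friday's |
|---|---|---|---|---|---|
| E | 0.10 M | 0.40 M | 0.20 M | 0.20 M | 0.20 M |
| temperature | 35 °C | 65 °C | 90 °C | 65 °C | 40 °C |
| remark | run made earlier | run made earlier |  |  |  |
| time |  |  | 2.0 min | 2.0 min | 2.0 min |

| beta: time / min | beta: Q / % | eta: time / min | eta: Q / % |
|---|---|---|---|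
| 2.50 | 0.2 | 1.50 | 1.6 |
| 5.00 | 0.9 | 3.00 | 3.5 |
| 12.0 | 0 | 5.00 | 4.6 |
| 30.0 | 1.3 | 6.00 | 5.5 |

(standard deviation of a reading: 0.3 percentage points)

- the best flask by amount of Q, in percent of the E charged; "all alike" if 1.5 percentage points covers them all (Monday's / Tuesday's / Friday's / all alike)
- amount of Q at the end, in percent of the E charged, Monday's
- amount of Q at the end, in percent of the E charged, Tuesday's
- amount of Q at the end, in percent of the E charged, Friday's

- percentages count the E that a species holds: one L counts as two
- the analysis behind the earlier runs scatters by 0.3 percentage points, standard deviation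
- steps that have been proposed: E -> Q; 2 E -> L; Q <-> D

We fold the givens into one number, N. The eta reading at 3.00 min gives a fractional rate of 0.0117 min⁻¹ at 65 °C. The beta reading at 30.0 min, which stands furthest above the scatter, gives 4.33 × 10⁻⁴ min⁻¹ at 35 °C. As read, that is a rise of 26.9, with the scatter of both readings in it, and we put it all on temperature although the two charges differ too. Spread evenly over reciprocal absolute temperature, it gives Monday's N = 0.239: the run time over the time constant of Q's appearance, a Damköhler number. For Tuesday's N is 0.0233, for Friday's 0.00157.

N assumes a full charge throughout, so we go round once more and multiply N by one minus half of N. Monday's becomes 21.1% and Tuesday's 2.31%, while Friday's stays near 0.157%. By this reckoning Monday's leads Tuesday's by 19 percentage points, above the margin.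

Was one number enough? The same reckoning for eta at 6.00 min gives 6.75%, but the reading is 5.5%, a gap of 1.3 points against a scatter of 0.3 points. So the readings point to a further loss, and these readings of Q do not show its step.

The forecast, holding that “early rates dominate”, gave 9.5%, 2.3% and 0.4% for Monday's, Tuesday's and Friday's, and differs from us on Monday's and Friday's. The simulation gives 22.2%, 2.85% and 0.160%, so Monday's is best.

    E → Q (k = 0.00440 s⁻¹, Ea = 109 kJ mol⁻¹)
    2 E → L (k = 0.0240 M⁻¹ s⁻¹, Ea = 66.0 kJ mol⁻¹)
    Q ⇌ D (K = 0.340, k = 0.0320 s⁻¹, Ea = 90.0 kJ mol⁻¹, ΔH = 11.0 kJ mol⁻¹)
    (constants at 90 °C)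

Monday's stands 1.1 points above our 21.1%. Taking the temperature dependence of the step from E to Q away turns the gap between Monday's and Friday's from 22 points into −0.077 points. A neighbour of Monday's charged with 0.80 M keeps N = 0.239 and so 21.1%, since N is reckoned in fractions of the charge. The simulation gives it 13.1%, with 69.7% of the charge in L.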